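The lower pyran ring (ring F: O1, C2, C3, C4, C4a, C8a) is cut at C2–C3. C2, bonded to O1 and to the 4-hydroxyphenyl ring E, is traced to an ester carbonyl carbon; C3–C4 to an allyl group ortho to O1 on ring D. A titanium-alkylidene carbonyl–olefin metathesis of 6-allyl-2,3-bis(benzyloxy)phenyl 4-(benzyloxy)benzoate closes ring F as an achiral 2-aryl-4H-chromene, and reagent-controlled hydroboration then sets C2 and C3. The same flavan-3-ol feeds both halves: benzylic oxidation and reduction give the 3,4-trans-diol lower unit; C3 inversion and C4 activation give the 2,3-cis upper electrophile; a silver-promoted C4–C6 coupling joins them.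

Key step: step 5

Remark on naming: the upper flavan unit carries rings A (benzo), B (aryl) and C (pyran); the lower unit carries rings D (benzo), E (aryl) and F (pyran). Each unit is numbered O1, C2, C3, C4, C4a, C5–C8, C8a. Bn = benzyl.

Step 1
Reactants: 1 pyrogallol; 2 allyl bromide
Product: 3 3-(allyloxy)benzene-1,2-diol
Conditions: Na2B4O7·10H2O, NaOH, H2O, rt, argon; then aq. HCl
Reagents that add atoms: none
Why: Borate ester formation ties up two vicinal hydroxyls of pyrogallol, so the Williamson O-allylation should take place at the remaining terminal phenol.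

Step 2
Reactants: 3 3-(allyloxy)benzene-1,2-diol
Product: 4 1-(allyloxy)-2,3-bis(benzyloxy)benzene
Conditions: BnBr, K2CO3, DMF, 60 °C
Reagents that add atoms: benzyl bromide, BrCc1ccccc1
Why: Williamson etherification of both free phenols installs protecting groups that should survive every later step and leave together at the end.

Step 3
Reactants: 4 1-(allyloxy)-2,3-bis(benzyloxy)benzene
Product: 5 6-allyl-2,3-bis(benzyloxy)phenol
Conditions: PhNEt2, 200 °C
Reagents that add atoms: none
Why: The aromatic Claisen rearrangement ([3,3]-sigmatropic) delivers the allyl group to the only free ortho position, which forms the future C4a–C4 bond and frees the phenol that becomes O1 of ring F.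

Step 4
Reactants: 5 6-allyl-2,3-bis(benzyloxy)phenol; 6 4-(benzyloxy)benzoyl chloride
Product: 7 6-allyl-2,3-bis(benzyloxy)phenyl 4-(benzyloxy)benzoate
Conditions: Et3N, DMAP (cat.), CH2Cl2, 0 °C to rt
Reagents that add atoms: none
Why: DMAP-catalysed O-acylation of the phenol joins O1 to the carbon that becomes C2 and brings in ring E.

Step 5
Reactants: 7 6-allyl-2,3-bis(benzyloxy)phenyl 4-(benzyloxy)benzoate
Product: 8 7,8-bis(benzyloxy)-2-[4-(benzyloxy)phenyl]-4H-chromene
Conditions: TiCl4, TMEDA, Zn, PbCl2 (cat.), CH3CHBr2, THF–CH2Cl2, 0 to 65 °C; base-washed silica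
Reagents that add atoms: none
Why: Zn/PbCl2 reduction of TiCl4–TMEDA in the presence of CH3CHBr2 gives a titanium ethylidene, which exchanges with the terminal alkene of 7 ([2+2]/retro-[2+2], propene lost) to place a titanium alkylidene on C3; this adds across the ester C=O to an oxatitanacyclobutane that collapses to the C2=C3 enol ether, the carbonyl oxygen leaving on titanium. The closest known reaction is the Takai–Utimoto-type olefinic-ester cyclisation to cyclic enol ethers (carbonyl–olefin metathesis), and aryl benzoates are classical substrates for titanium alkylidenes. Ring F closes as a six-membered ring by intramolecular carbonyl olefination, formally a 6-endo ring-closing metathesis between C3 and the C2 carbonyl. No stereocenter is formed: 8 is achiral, and its trisubstituted C2=C3 enol ether is the handle through which C2 and C3 are set in step 6. The step needs alkene exchange and carbonyl olefination without allyl-to-propenyl migration (which would lead to a benzofuran) and without acid-induced isomerisation of the 4H-chromene; the amine-buffered, non-basic reagent and the basic work-up should secure this, and benzyl ethers are inert to the reagent.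

Step 6
Reactants: 8 7,8-bis(benzyloxy)-2-[4-(benzyloxy)phenyl]-4H-chromene
Product: 10 (2R,3S)-7,8-bis(benzyloxy)-2-[4-(benzyloxy)phenyl]chroman-3-ol, via chroman-3-yl(isopinocampheyl)borane 9 (not isolated)
Conditions: IpcBH2 [prepared from (+)-α-pinene], Et2O–THF, −25 °C; then NaOH, H2O2, 0 °C to rt
Reagents that add atoms: monoisopinocampheylborane (to 9), C[C@H]1[C@H](B)C[C@@H]2C[C@H]1C2(C)C; hydrogen peroxide, OO
Why: In this Brown asymmetric hydroboration boron adds to C3 (β to O1 and to the aryl group) and hydrogen to C2 in a syn fashion, which gives the 2,3-trans relationship; the isopinocampheyl group should select the alkene face as it does for 1-arylcycloalkenes, which corresponds to (2R,3S), and the oxidation goes with retention.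

Step 7
Reactants: 10 (2R,3S)-7,8-bis(benzyloxy)-2-[4-(benzyloxy)phenyl]chroman-3-ol
Product: 12 (2R,3R)-7,8-bis(benzyloxy)-2-[4-(benzyloxy)phenyl]-3-hydroxychroman-4-one, via 4β-hydroxyflavan-3-ol 11 (not isolated)
Conditions: DDQ (2.5 equiv), CH2Cl2–H2O, rt
Reagents that add atoms: water, O
Why: DDQ abstracts hydride from C4 (benzylic, para to the 7-benzyloxy group, ortho to O1), water traps the cation as 11, and a second DDQ dehydrogenation of this activated benzylic alcohol should give the aryl ketone without touching C2 or C3 (benzylic C–H oxidation).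

Step 8
Reactants: 12 (2R,3R)-7,8-bis(benzyloxy)-2-[4-(benzyloxy)phenyl]-3-hydroxychroman-4-one
Product: 13 (2R,3S,4R)-7,8-bis(benzyloxy)-2-[4-(benzyloxy)phenyl]chroman-3,4-diol
Conditions: NaBH4, THF–MeOH, 0 °C
Reagents that add atoms: none
Why: Borohydride reduction of a 2,3-trans-3-hydroxyflavanone delivers hydride to C4 from the face of the 3-hydroxyl (axial attack), which should give the diequatorial 3,4-trans-diol and set C4 as R, as in the known reduction of dihydroflavonols to flavan-3,4-diols.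

Step 9
Reactants: 13 (2R,3S,4R)-7,8-bis(benzyloxy)-2-[4-(benzyloxy)phenyl]chroman-3,4-diol
Product: 14 3,4-di-O-acetate of 13 (2,3-trans-3,4-trans)
Conditions: Ac2O, pyridine, DMAP (cat.), rt
Reagents that add atoms: acetic anhydride, CC(=O)OC(C)=O
Why: DMAP-catalysed acetylation blocks both hydroxyls against O-alkylation in step 14 and turns the C4 oxygen into a hard leaving group that a thiophilic promoter should leave alone.

Step 10
Reactants: 10 (2R,3S)-7,8-bis(benzyloxy)-2-[4-(benzyloxy)phenyl]chroman-3-ol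
Product: 15 (2R)-7,8-bis(benzyloxy)-2-[4-(benzyloxy)phenyl]chroman-3-one
Conditions: Dess–Martin periodinane, pyridine, CH2Cl2, rt
Reagents that add atoms: none
Why: Dess–Martin oxidation of the secondary alcohol under buffered, non-enolising conditions should keep the C2 stereocenter next to the new ketone.

Step 11
Reactants: 15 (2R)-7,8-bis(benzyloxy)-2-[4-(benzyloxy)phenyl]chroman-3-one
Product: 16 (2R,3R)-7,8-bis(benzyloxy)-2-[4-(benzyloxy)phenyl]chroman-3-ol
Conditions: LiBH(s-Bu)3, THF, −78 °C; then H2O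
Reagents that add atoms: none
Why: Equatorial attack of the bulky hydride on the C3 ketone (steric approach control) should give the axial alcohol, cis to the equatorial 2-aryl group, which sets C3 as R (2,3-cis).

Step 12
Reactants: 16 (2R,3R)-7,8-bis(benzyloxy)-2-[4-(benzyloxy)phenyl]chroman-3-ol
Product: 17 (2R,3R,4S)-7,8-bis(benzyloxy)-2-[4-(benzyloxy)phenyl]-4-(2-ethoxyethoxy)chroman-3-ol
Conditions: DDQ, 2-ethoxyethanol, CH2Cl2, rt
Reagents that add atoms: 2-ethoxyethanol, CCOCCO
Why: DDQ-mediated oxidative C4–H alkoxylation: hydride abstraction gives the C4 cation, which the alcohol should capture trans to the 3-hydroxyl and to the 2-aryl group (4β).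

Step 13
Reactants: 17 (2R,3R,4S)-7,8-bis(benzyloxy)-2-[4-(benzyloxy)phenyl]-4-(2-ethoxyethoxy)chroman-3-ol
Product: 18 (2R,3S,4S)-4-(1,3-benzothiazol-2-ylsulfanyl)-7,8-bis(benzyloxy)-2-[4-(benzyloxy)phenyl]chroman-3-ol
Conditions: AlMe3, 2-mercaptobenzothiazole, CH2Cl2, 0 °C to rt
Reagents that add atoms: 2-mercaptobenzothiazole, S=c1[nH]c2ccccc2s1
Why: The dimethylaluminium thiolate formed in the flask ionises the chelating C4 ether and delivers sulfur to the same β-face, trans to the 3-oxygen (SN1 substitution), giving a leaving group that only a soft thiophile activates.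

Step 14
Reactants: 18 (2R,3S,4S)-4-(1,3-benzothiazol-2-ylsulfanyl)-7,8-bis(benzyloxy)-2-[4-(benzyloxy)phenyl]chroman-3-ol; 14 3,4-di-O-acetate of 13
Product: 19 hexa-O-benzyl-epioritin-(4β→6)-oritin-4α-ol 3,4-di-O-acetate (acetates on ring F)
Conditions: AgBF4, 2,6-di-tert-butyl-4-methylpyridine, THF, 0 °C; 14 in fourfold excess
Reagents that add atoms: none
Why: AgBF4 removes the thiolate to give the C4 cation of the 2,3-cis unit, and Friedel–Crafts attack by C6 of ring D (para to O1, ortho to the 7-benzyloxy group; C5 is peri-hindered) from the β-face, anti to the 3-hydroxyl and the 2-aryl group, should set upper C4 as R (4β), while the hard C4 acetate of 14 is not activated by the soft promoter.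

Step 15
Reactants: 19 hexa-O-benzyl-epioritin-(4β→6)-oritin-4α-ol 3,4-di-O-acetate
Product: 20 hexa-O-benzyl-epioritin-(4β→6)-oritin-4α-ol
Conditions: K2CO3 (cat.), MeOH–THF, rt
Reagents that add atoms: none
Why: Zemplén-type transesterification cleaves the acyl–oxygen bonds, so C3 and C4 of ring F keep their configuration.

Step 16
Reactants: 20 hexa-O-benzyl-epioritin-(4β→6)-oritin-4α-ol
Product: 21 epioritin-(4β→6)-oritin-4α-ol (target)
Conditions: H2 (1 atm), Pd(OH)2/C, NaHCO3 (trace), THF–MeOH, rt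
Reagents that add atoms: none
Why: Hydrogenolysis of the six benzyl ethers under neutral buffered conditions, in which the unhindered O-benzyl groups should cleave faster than the secondary benzylic C4–OH of ring F.

Compound list
1 | pyrogallol | Oc1cccc(O)c1O | starting material
2 | allyl bromide | C=CCBr | starting material
3 | 3-(allyloxy)benzene-1,2-diol | C=CCOc1cccc(O)c1O | intermediate
4 | 1-(allyloxy)-2,3-bis(benzyloxy)benzene | C=CCOc1cccc(OCc2ccccc2)c1OCc1ccccc1 | intermediate
5 | 6-allyl-2,3-bis(benzyloxy)phenol | C=CCc1ccc(OCc2ccccc2)c(OCc2ccccc2)c1O | intermediate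
6 | 4-(benzyloxy)benzoyl chloride | O=C(Cl)c1ccc(OCc2ccccc2)cc1 | starting material
7 | 6-allyl-2,3-bis(benzyloxy)phenyl 4-(benzyloxy)benzoate | C=CCc1ccc(OCc2ccccc2)c(OCc2ccccc2)c1OC(=O)c1ccc(OCc2ccccc2)cc1 | intermediate
8 | 7,8-bis(benzyloxy)-2-[4-(benzyloxy)phenyl]-4H-chromene | O1C(c2ccc(OCc3ccccc3)cc2)=CCc2ccc(OCc3ccccc3)c(OCc3ccccc3)c21 | intermediate
9 | [(2S,3S)-7,8-bis(benzyloxy)-2-(4-benzyloxyphenyl)chroman-3-yl](isopinocampheyl)borane | C[C@H]1[C@H](B[C@H]2Cc3ccc(OCc4ccccc4)c(OCc4ccccc4)c3O[C@@H]2c2ccc(OCc3ccccc3)cc2)C[C@@H]2C[C@H]1C2(C)C | intermediate (not isolated)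
10 | (2R,3S)-7,8-bis(benzyloxy)-2-[4-(benzyloxy)phenyl]chroman-3-ol (tri-O-benzyl-oritin) | O[C@H]1Cc2ccc(OCc3ccccc3)c(OCc3ccccc3)c2O[C@@H]1c1ccc(OCc2ccccc2)cc1 | intermediate
11 | (2R,3S,4S)-7,8-bis(benzyloxy)-2-[4-(benzyloxy)phenyl]chroman-3,4-diol (4β-hydroxy, expected main epimer) | O[C@H]1[C@@H](O)c2ccc(OCc3ccccc3)c(OCc3ccccc3)c2O[C@@H]1c1ccc(OCc2ccccc2)cc1 | intermediate (not isolated)
12 | (2R,3R)-7,8-bis(benzyloxy)-2-[4-(benzyloxy)phenyl]-3-hydroxychroman-4-one | O[C@H]1C(=O)c2ccc(OCc3ccccc3)c(OCc3ccccc3)c2O[C@@H]1c1ccc(OCc2ccccc2)cc1 | intermediate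
13 | (2R,3S,4R)-7,8-bis(benzyloxy)-2-[4-(benzyloxy)phenyl]chroman-3,4-diol | O[C@H]1[C@H](O)c2ccc(OCc3ccccc3)c(OCc3ccccc3)c2O[C@@H]1c1ccc(OCc2ccccc2)cc1 | intermediate
14 | 3,4-di-O-acetate of 13 (2,3-trans-3,4-trans) | CC(=O)O[C@H]1[C@H](OC(C)=O)c2ccc(OCc3ccccc3)c(OCc3ccccc3)c2O[C@@H]1c1ccc(OCc2ccccc2)cc1 | intermediate
15 | (2R)-7,8-bis(benzyloxy)-2-[4-(benzyloxy)phenyl]chroman-3-one | O=C1Cc2ccc(OCc3ccccc3)c(OCc3ccccc3)c2O[C@@H]1c1ccc(OCc2ccccc2)cc1 | intermediate
16 | (2R,3R)-7,8-bis(benzyloxy)-2-[4-(benzyloxy)phenyl]chroman-3-ol (tri-O-benzyl-epioritin) | O[C@@H]1Cc2ccc(OCc3ccccc3)c(OCc3ccccc3)c2O[C@@H]1c1ccc(OCc2ccccc2)cc1 | intermediate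
17 | (2R,3R,4S)-7,8-bis(benzyloxy)-2-[4-(benzyloxy)phenyl]-4-(2-ethoxyethoxy)chroman-3-ol | O[C@@H]1[C@@H](OCCOCC)c2ccc(OCc3ccccc3)c(OCc3ccccc3)c2O[C@@H]1c1ccc(OCc2ccccc2)cc1 | intermediate
18 | (2R,3S,4S)-4-(1,3-benzothiazol-2-ylsulfanyl)-7,8-bis(benzyloxy)-2-[4-(benzyloxy)phenyl]chroman-3-ol | O[C@@H]1[C@@H](Sc2nc3ccccc3s2)c2ccc(OCc3ccccc3)c(OCc3ccccc3)c2O[C@@H]1c1ccc(OCc2ccccc2)cc1 | intermediate
19 | hexa-O-benzyl-epioritin-(4β→6)-oritin-4α-ol 3,4-di-O-acetate | c1ccccc1COc1ccc([C@H]2Oc3c(ccc(OCc4ccccc4)c3OCc3ccccc3)[C@H](c3cc4c(c(OCc5ccccc5)c3OCc3ccccc3)O[C@H](c3ccc(OCc5ccccc5)cc3)[C@@H](OC(C)=O)[C@@H]4OC(C)=O)[C@H]2O)cc1 | intermediate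
20 | hexa-O-benzyl-epioritin-(4β→6)-oritin-4α-ol | c1ccccc1COc1ccc([C@H]2Oc3c(ccc(OCc4ccccc4)c3OCc3ccccc3)[C@H](c3cc4c(c(OCc5ccccc5)c3OCc3ccccc3)O[C@H](c3ccc(OCc5ccccc5)cc3)[C@@H](O)[C@@H]4O)[C@H]2O)cc1 | intermediate
21 | epioritin-(4β→6)-oritin-4α-ol; (2R,3S,4R)-6-[(2R,3R,4S)-3,7,8-trihydroxy-2-(4-hydroxyphenyl)chroman-4-yl]-2-(4-hydroxyphenyl)chromane-3,4,7,8-tetrol | Oc1ccc([C@H]2Oc3c(ccc(O)c3O)[C@H](c3cc4c(c(O)c3O)O[C@H](c3ccc(O)cc3)[C@@H](O)[C@@H]4O)[C@H]2O)cc1 | target

Total step count: 16. Longest linear sequence: 13 steps (steps 1–6, 10–16).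

Steps most likely to fail

Step 14. The cation from 18 may be captured by C6 or by the 3-hydroxyl of a second molecule of 18 (self-condensation) faster than by ring D of 14, which is only moderately nucleophilic. The fallback sets out from 17 and comes back to the route at 21. NBS in CH2Cl2 at −78 °C brominates the most activated arene position, C6 of ring A, to give (2R,3R,4S)-6-bromo-7,8-bis(benzyloxy)-2-[4-(benzyloxy)phenyl]-4-(2-ethoxyethoxy)chroman-3-ol F2. AlMe3 and 2-mercaptobenzothiazole convert it into the C6-capped 4β-(benzothiazol-2-ylsulfanyl) electrophile F3. AgBF4 coupling with 14 gives the 6-bromo dimer diacetate F4, which can no longer chain-extend. K2CO3 in MeOH gives the 6-bromo dimer diol F5. Hydrogenolysis over Pd(OH)2/C with Et3N then removes the benzyl groups and the bromine together and gives 21.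

Step 5. The titanium ethylidene may olefinate the ester before it exchanges with the allyl group, leaving an acyclic enol ether, or the allyl double bond may migrate into conjugation. The fallback sets out from 7 and comes back at 8. Methylenation of the ester with Cp2TiMe2 (toluene, 70 °C) gives 6-allyl-2,3-bis(benzyloxy)phenyl 1-[4-(benzyloxy)phenyl]vinyl ether F1. Ring-closing metathesis with the second-generation Grubbs catalyst (toluene, 80 °C) then closes the same C2=C3 bond with loss of ethylene and gives 8.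

Step 16. Hydrogenolytic loss of the benzylic C4 hydroxyl of ring F may compete with debenzylation, or the hydroxyl may ionise once the phenols are free. The fallback sets out from 20 and comes back at 21. MnO2 in CH2Cl2 oxidises only the activated benzylic C4–OH of ring F to give the hexa-O-benzyl dimer ketone F6. Hydrogenolysis over Pd(OH)2/C gives the free phenolic 3-hydroxyflavanone dimer F7. NaBH4 in EtOH then reduces the ketone, as for free dihydroflavonols, to the 3,4-trans-diol 21.

Further compounds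
F1 | step 5 | 6-allyl-2,3-bis(benzyloxy)phenyl 1-[4-(benzyloxy)phenyl]vinyl ether | C=CCc1ccc(OCc2ccccc2)c(OCc2ccccc2)c1OC(=C)c1ccc(OCc2ccccc2)cc1
F2 | step 14 | (2R,3R,4S)-6-bromo-7,8-bis(benzyloxy)-2-[4-(benzyloxy)phenyl]-4-(2-ethoxyethoxy)chroman-3-ol | O[C@@H]1[C@@H](OCCOCC)c2cc(Br)c(OCc3ccccc3)c(OCc3ccccc3)c2O[C@@H]1c1ccc(OCc2ccccc2)cc1
F3 | step 14 | 4β-(1,3-benzothiazol-2-ylsulfanyl)-6-bromo-7,8-bis(benzyloxy)-2-[4-(benzyloxy)phenyl]chroman-3-ol (2,3-cis) | O[C@@H]1[C@@H](Sc2nc3ccccc3s2)c2cc(Br)c(OCc3ccccc3)c(OCc3ccccc3)c2O[C@@H]1c1ccc(OCc2ccccc2)cc1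
F4 | step 14 | 6-bromo (ring A) derivative of 19 | c1ccccc1COc1ccc([C@H]2Oc3c(cc(Br)c(OCc4ccccc4)c3OCc3ccccc3)[C@H](c3cc4c(c(OCc5ccccc5)c3OCc3ccccc3)O[C@H](c3ccc(OCc5ccccc5)cc3)[C@@H](OC(C)=O)[C@@H]4OC(C)=O)[C@H]2O)cc1
F5 | step 14 | 6-bromo (ring A) derivative of 20 | c1ccccc1COc1ccc([C@H]2Oc3c(cc(Br)c(OCc4ccccc4)c3OCc3ccccc3)[C@H](c3cc4c(c(OCc5ccccc5)c3OCc3ccccc3)O[C@H](c3ccc(OCc5ccccc5)cc3)[C@@H](O)[C@@H]4O)[C@H]2O)cc1
F6 | step 16 | hexa-O-benzyl dimer with ring F as (2R,3R)-3-hydroxychroman-4-one | c1ccccc1COc1ccc([C@H]2Oc3c(ccc(OCc4ccccc4)c3OCc3ccccc3)[C@H](c3cc4c(c(OCc5ccccc5)c3OCc3ccccc3)O[C@H](c3ccc(OCc5ccccc5)cc3)[C@@H](O)C4=O)[C@H]2O)cc1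
F7 | step 16 | free phenolic dimer with ring F as (2R,3R)-3-hydroxychroman-4-one | Oc1ccc([C@H]2Oc3c(ccc(O)c3O)[C@H](c3cc4c(c(O)c3O)O[C@H](c3ccc(O)cc3)[C@@H](O)C4=O)[C@H]2O)cc1
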